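**Plan**

- Chain locants run from C1' (benzylic CH2) to C15' (terminal CMe2). The retrosynthesis first cuts C12'–C13' (prenyl ketone from a C12' aldehyde), then cuts C3'–C4' and C5'–C6' together.
- Enabling feature: the carbinol carbon C5' lies between the alkene carbon C6' and the methylene C4', which is bonded to the alkene carbon C3'. C4'–C5' can therefore come from a vinyl group stitched between two alkenyl partners. The arene is the only ring and no ring is formed.
- Forward order: the west (E)-alkenyl bromide (arene, C1'–C3') is made from 4-methoxy-2-methylphenol. The east (E)-alkenylboronate (C6'–C12') is made from methyl (S)-3-hydroxy-2-methylpropanoate. Both are joined with vinyllithium in one three-component step, and C13'–C15' is added last.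
- Stereochemistry: C11' comes from the hydroxy ester. C5' is set by the chiral palladium–bisphosphine catalyst and kept by a retentive C–B oxidation. The 2'E alkene comes from syn hydrozirconation and the 6'E alkene from syn carboalumination.

Key step: step 13

**Remarks on the chemistry**

- Vinyllithium is taken as a halide-free THF solution, purchased or made beforehand from tetravinylstannane and n-BuLi.
- The ligand is written as its (Sp,Sp) antipode. The sense of induction is to be checked by Mosher ester analysis of the C5' alcohol, and the mirror-image ligand is used if the 5'S alcohol should form.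

**West fragment**

Step 1
Reactants: 1 4-methoxy-2-methylphenol
Product: 2 2-hydroxy-5-methoxy-3-methylbenzaldehyde
Conditions: (CH2O)n, MgCl2, Et3N, MeCN, reflux; aq. HCl work-up
Reagents that add atoms: paraformaldehyde (formaldehyde unit), C=O
Why: Magnesium-mediated ortho-formylation (Casnati–Skattebøl reaction) delivers formaldehyde to C6, the only free ortho position, and a second formaldehyde oxidises the benzylic alkoxide by hydride transfer.

Step 2
Reactants: 2 2-hydroxy-5-methoxy-3-methylbenzaldehyde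
Product: 3 2-[(tert-butyldimethylsilyl)oxy]-5-methoxy-3-methylbenzaldehyde
Conditions: TBSCl, imidazole, DMAP (cat.), DMF, rt
Reagents that add atoms: tert-butyldimethylsilyl chloride, CC(C)(C)[Si](C)(C)Cl
Why: Standard silylation of a phenol; the two ortho substituents slow it but later shield the aryl silyl ether from base and nucleophiles.

Step 3
Reactants: 3 2-[(tert-butyldimethylsilyl)oxy]-5-methoxy-3-methylbenzaldehyde
Product: 4 {2-[(tert-butyldimethylsilyl)oxy]-5-methoxy-3-methylphenyl}methanol
Conditions: NaBH4, MeOH/THF, 0 °C; aq. NH4Cl quench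
Reagents that add atoms: none
Why: Borohydride reduction of the aldehyde, kept cold and brief with a neutral quench so that the silyl group does not shift from the phenolic to the benzylic oxygen.

Step 4
Reactants: 4 {2-[(tert-butyldimethylsilyl)oxy]-5-methoxy-3-methylphenyl}methanol
Product: 5 [2-(bromomethyl)-4-methoxy-6-methylphenoxy](tert-butyl)dimethylsilane
Conditions: CBr4, PPh3, CH2Cl2, 0 °C
Reagents that add atoms: carbon tetrabromide, BrC(Br)(Br)Br
Why: Appel bromination under neutral conditions converts the benzylic alcohol into the bromide without touching the aryl silyl ether.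

Step 5
Reactants: 5 [2-(bromomethyl)-4-methoxy-6-methylphenoxy](tert-butyl)dimethylsilane; 6 prop-1-yn-1-ylmagnesium bromide
Product: 7 [2-(but-2-yn-1-yl)-4-methoxy-6-methylphenoxy](tert-butyl)dimethylsilane
Conditions: CuBr·SMe2 (10 mol %), THF, 0 °C → 50 °C
Reagents that add atoms: none
Why: Copper-catalysed substitution of a benzylic bromide by an alkynyl Grignard reagent forms C1'–C2' under conditions too weakly basic to isomerise the 1-aryl-2-butyne to an allene.

Step 6
Reactants: 7 [2-(but-2-yn-1-yl)-4-methoxy-6-methylphenoxy](tert-butyl)dimethylsilane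
Product: 9 {2-[(E)-3-bromobut-2-en-1-yl]-4-methoxy-6-methylphenoxy}(tert-butyl)dimethylsilane, via alkenylzirconocene chloride 8 (not isolated)
Conditions: Cp2Zr(H)Cl (2.5 equiv), THF, 50 °C; then NBS, 0 °C
Reagents that add atoms: N-bromosuccinimide, O=C1CCC(=O)N1Br
Why: Hydrozirconation with excess Cp2Zr(H)Cl under equilibrating conditions places zirconium by syn addition on the methyl-bearing carbon C3' (the less hindered end), and bromodezirconation with NBS goes with retention, so the 2'E bromide should result.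

**East fragment**

Step 7
Reactants: 10 methyl (S)-3-hydroxy-2-methylpropanoate
Product: 11 methyl (2S)-2-methyl-3-[(triethylsilyl)oxy]propanoate
Conditions: TESCl, imidazole, CH2Cl2, 0 °C
Reagents that add atoms: chlorotriethylsilane, CC[Si](CC)(CC)Cl
Why: Silylation of the primary alcohol under mild conditions that do not touch the α-stereocentre of the ester.

Step 8
Reactants: 11 methyl (2S)-2-methyl-3-[(triethylsilyl)oxy]propanoate
Product: 12 (2R)-2-methyl-3-[(triethylsilyl)oxy]propan-1-ol
Conditions: i-Bu2AlH (2.2 equiv), CH2Cl2, −78 °C → 0 °C; aq. KNaC4H4O6 work-up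
Reagents that add atoms: none
Why: Ester reduction with i-Bu2AlH at low temperature, where the aluminium alkoxide does not promote silyl migration between the two oxygens, which would amount to racemisation.

Step 9
Reactants: 12 (2R)-2-methyl-3-[(triethylsilyl)oxy]propan-1-ol
Product: 13 (2S)-2-methyl-3-[(triethylsilyl)oxy]propyl 4-methylbenzenesulfonate
Conditions: TsCl, Et3N, DMAP (cat.), CH2Cl2, 0 °C → rt
Reagents that add atoms: p-toluenesulfonyl chloride, Cc1ccc(cc1)S(Cl)(=O)=O
Why: Sulfonylation of the primary alcohol installs a leaving group at the future C10' and leaves the triethylsilyl ether intact.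

Step 10
Reactants: 13 (2S)-2-methyl-3-[(triethylsilyl)oxy]propyl 4-methylbenzenesulfonate; 14 (4-bromobut-1-yn-1-yl)trimethylsilane
Product: 16 triethyl{[(2R)-2-methyl-7-(trimethylsilyl)hept-6-yn-1-yl]oxy}silane, via alkynyl Grignard reagent 15 (not isolated)
Conditions: 14, Mg turnings, THF, rt → 40 °C; then 13, Li2CuCl4 (5 mol %), THF, −20 °C → rt
Reagents that add atoms: none
Why: Copper-catalysed sp3–sp3 coupling of a primary tosylate with a primary alkyl Grignard reagent forms C9'–C10' by displacement one carbon away from the stereocentre, which is therefore unaffected.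

Step 11
Reactants: 16 triethyl{[(2R)-2-methyl-7-(trimethylsilyl)hept-6-yn-1-yl]oxy}silane
Product: 17 triethyl{[(2R)-2-methylhept-6-yn-1-yl]oxy}silane
Conditions: K2CO3, MeOH, rt
Reagents that add atoms: none
Why: Base-catalysed methanolysis cleaves the C(sp)–Si bond of the alkynylsilane, while the alkyl triethylsilyl ether is stable to K2CO3 in methanol at room temperature.

Step 12
Reactants: 17 triethyl{[(2R)-2-methylhept-6-yn-1-yl]oxy}silane; 18 2-isopropoxy-4,4,5,5-tetramethyl-1,3,2-dioxaborolane
Product: 20 triethyl{[(2R,6E)-2,6-dimethyl-7-(4,4,5,5-tetramethyl-1,3,2-dioxaborolan-2-yl)hept-6-en-1-yl]oxy}silane, via alkenyldimethylalane 19 (not isolated)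
Conditions: AlMe3 (2 equiv), Cp2ZrCl2 (0.25 equiv), CH2Cl2, 0 °C → rt; then 18 (3 equiv), 0 °C → rt
Reagents that add atoms: trimethylaluminium, C[Al](C)C
Why: Negishi zirconium-catalysed carboalumination adds methyl and aluminium syn across the terminal alkyne with aluminium on the terminal carbon, and the alkenyl group is then transferred from aluminium to boron of the alkoxyboronate with retention, giving the 6'E alkenylboronate.

**Union and endgame**

Step 13
Reactants: 20 triethyl{[(2R,6E)-2,6-dimethyl-7-(4,4,5,5-tetramethyl-1,3,2-dioxaborolan-2-yl)hept-6-en-1-yl]oxy}silane; 21 vinyllithium; 9 {2-[(E)-3-bromobut-2-en-1-yl]-4-methoxy-6-methylphenoxy}(tert-butyl)dimethylsilane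
Product: 23 tert-butyl{2-[(2E,5R,6E,11R)-3,7,11-trimethyl-5-(4,4,5,5-tetramethyl-1,3,2-dioxaborolan-2-yl)-12-[(triethylsilyl)oxy]dodeca-2,6-dien-1-yl]-4-methoxy-6-methylphenoxy}dimethylsilane, via lithium bis(alkenyl)borate 22 (not isolated)
Conditions: 20, 21 (1.0 equiv), THF, 0 °C → rt; then 9 (1.1 equiv), Pd(OAc)2 (3 mol %, divalent palladium precatalyst), (Sp,Sp)-1,1'-bis[bis(4-methoxy-3,5-dimethylphenyl)phosphino]-2,2'-bis[(R)-α-(dimethylamino)benzyl]ferrocene (a MandyPhos ligand, 3.6 mol %), NaOTf (2 equiv), THF, 60 °C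
Reagents that add atoms: none
Why: Vinyllithium adds to boron of 20 to give borate 22; oxidative addition of bromide 9 to zerovalent palladium and bromide abstraction by NaOTf give a cationic alkenylpalladium species that binds the unsubstituted vinyl group of 22, whereupon the C6' alkenyl group shifts from boron to C5' anti to palladium as palladium bonds to C4', and reductive elimination then joins C4' to C3'. The closest known reaction type is the enantioselective conjunctive cross-coupling of bis(alkenyl)borates with C(sp2) electrophiles, which gives α-chiral allylic boronates. No ring is closed. C5' is the only new stereocentre and is set by the chiral bisphosphine on palladium, which selects one face of the vinyl group, while C11' is too remote to interfere. The step needs the trisubstituted alkenyl group to migrate and the vinyl group to accept, and this is secured because only the unhindered vinyl group can coordinate palladium and place the metal on a primary carbon, whereas the alternative would put palladium on the fully substituted C7'. Both E alkenes are carried over unchanged, because 1,2-migration, oxidative addition and reductive elimination all retain sp2 geometry.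

Step 14
Reactants: 23 tert-butyl{2-[(2E,5R,6E,11R)-3,7,11-trimethyl-5-(4,4,5,5-tetramethyl-1,3,2-dioxaborolan-2-yl)-12-[(triethylsilyl)oxy]dodeca-2,6-dien-1-yl]-4-methoxy-6-methylphenoxy}dimethylsilane
Product: 24 (2E,5R,6E,11R)-1-{2-[(tert-butyldimethylsilyl)oxy]-5-methoxy-3-methylphenyl}-3,7,11-trimethyl-12-[(triethylsilyl)oxy]dodeca-2,6-dien-5-ol
Conditions: NaBO3·4H2O, THF/H2O (1:1), rt
Reagents that add atoms: sodium perborate tetrahydrate (dimeric anion shown), [Na+].[Na+].O[B-]1(O)OO[B-](O)(O)OO1
Why: Perborate oxidation of the C–B bond proceeds by 1,2-migration from boron to oxygen with retention at C5' and without allylic transposition, and the mildly basic medium should spare both silyl ethers.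

Step 15
Reactants: 24 (2E,5R,6E,11R)-1-{2-[(tert-butyldimethylsilyl)oxy]-5-methoxy-3-methylphenyl}-3,7,11-trimethyl-12-[(triethylsilyl)oxy]dodeca-2,6-dien-5-ol
Product: 25 tert-butyl{[(2E,5R,6E,11R)-1-{2-[(tert-butyldimethylsilyl)oxy]-5-methoxy-3-methylphenyl}-3,7,11-trimethyl-12-[(triethylsilyl)oxy]dodeca-2,6-dien-5-yl]oxy}dimethylsilane
Conditions: TBSCl, imidazole, DMAP (cat.), DMF, rt
Reagents that add atoms: tert-butyldimethylsilyl chloride, CC(C)(C)[Si](C)(C)Cl
Why: Silylation of the secondary allylic alcohol under conditions that leave the primary triethylsilyl ether in place.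

Step 16
Reactants: 25 tert-butyl{[(2E,5R,6E,11R)-1-{2-[(tert-butyldimethylsilyl)oxy]-5-methoxy-3-methylphenyl}-3,7,11-trimethyl-12-[(triethylsilyl)oxy]dodeca-2,6-dien-5-yl]oxy}dimethylsilane
Product: 26 (2R,6E,8R,10E)-8-[(tert-butyldimethylsilyl)oxy]-12-{2-[(tert-butyldimethylsilyl)oxy]-5-methoxy-3-methylphenyl}-2,6,10-trimethyldodeca-6,10-dien-1-ol
Conditions: PPTS (0.2 equiv), MeOH/CH2Cl2 (1:1), 0 °C
Reagents that add atoms: none
Why: Mild acid-catalysed methanolysis removes the primary triethylsilyl ether far faster than the secondary and aryl tert-butyldimethylsilyl ethers, a standard silyl differentiation.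

Step 17
Reactants: 26 (2R,6E,8R,10E)-8-[(tert-butyldimethylsilyl)oxy]-12-{2-[(tert-butyldimethylsilyl)oxy]-5-methoxy-3-methylphenyl}-2,6,10-trimethyldodeca-6,10-dien-1-ol
Product: 27 (2R,6E,8R,10E)-8-[(tert-butyldimethylsilyl)oxy]-12-{2-[(tert-butyldimethylsilyl)oxy]-5-methoxy-3-methylphenyl}-2,6,10-trimethyldodeca-6,10-dienal
Conditions: Dess–Martin periodinane, NaHCO3, CH2Cl2, 0 °C → rt
Reagents that add atoms: none
Why: Buffered Dess–Martin oxidation gives the α-branched aldehyde without epimerising C11' or touching the alkenes; the aldehyde is used at once.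

Step 18
Reactants: 27 (2R,6E,8R,10E)-8-[(tert-butyldimethylsilyl)oxy]-12-{2-[(tert-butyldimethylsilyl)oxy]-5-methoxy-3-methylphenyl}-2,6,10-trimethyldodeca-6,10-dienal; 28 1-chloro-3-methylbut-2-ene
Product: 30 (6R,10E,12R,14E)-12-[(tert-butyldimethylsilyl)oxy]-16-{2-[(tert-butyldimethylsilyl)oxy]-5-methoxy-3-methylphenyl}-2,6,10,14-tetramethylhexadeca-2,10,14-trien-5-ol as both C12' epimers, via prenylbarium chloride 29 (not isolated)
Conditions: BaI2, lithium biphenylide (LiC12H10, 2 equiv), THF, rt; 28, −78 °C; then 27, −78 °C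
Reagents that add atoms: none
Why: Allylic barium reagents add to aldehydes through their α-carbon (allylbarium addition), so prenylbarium chloride should give the linear prenyl carbinol and not the reverse-prenyl isomer; the new C12' stereocentre forms as a mixture that is erased in the next step.

Step 19
Reactants: 30 (6R,10E,12R,14E)-12-[(tert-butyldimethylsilyl)oxy]-16-{2-[(tert-butyldimethylsilyl)oxy]-5-methoxy-3-methylphenyl}-2,6,10,14-tetramethylhexadeca-2,10,14-trien-5-ol as both C12' epimers
Product: 31 (6R,10E,12R,14E)-12-[(tert-butyldimethylsilyl)oxy]-16-{2-[(tert-butyldimethylsilyl)oxy]-5-methoxy-3-methylphenyl}-2,6,10,14-tetramethylhexadeca-2,10,14-trien-5-one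
Conditions: Dess–Martin periodinane, NaHCO3, CH2Cl2, 0 °C
Reagents that add atoms: none
Why: Buffered Dess–Martin oxidation of the homoallylic alcohol gives the β,γ-unsaturated ketone without moving the alkene into conjugation and without epimerising C11'.

Step 20
Reactants: 31 (6R,10E,12R,14E)-12-[(tert-butyldimethylsilyl)oxy]-16-{2-[(tert-butyldimethylsilyl)oxy]-5-methoxy-3-methylphenyl}-2,6,10,14-tetramethylhexadeca-2,10,14-trien-5-one
Product: 32 (6R,10E,12R,14E)-12-hydroxy-16-(2-hydroxy-5-methoxy-3-methylphenyl)-2,6,10,14-tetramethylhexadeca-2,10,14-trien-5-one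
Conditions: HF·pyridine, pyridine, THF, 0 °C → rt
Reagents that add atoms: none
Why: Fluoride-mediated desilylation with pyridine-buffered HF·pyridine cleaves the aryl and the secondary silyl ether under non-basic conditions, which avoids conjugation of the β,γ-unsaturated ketone and epimerisation at C11'.

**Compound list**

1 | 4-methoxy-2-methylphenol | COc1ccc(O)c(C)c1 | starting material
2 | 2-hydroxy-5-methoxy-3-methylbenzaldehyde | COc1cc(C)c(O)c(C=O)c1 | intermediate
3 | 2-[(tert-butyldimethylsilyl)oxy]-5-methoxy-3-methylbenzaldehyde | COc1cc(C)c(O[Si](C)(C)C(C)(C)C)c(C=O)c1 | intermediate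
4 | {2-[(tert-butyldimethylsilyl)oxy]-5-methoxy-3-methylphenyl}methanol | COc1cc(C)c(O[Si](C)(C)C(C)(C)C)c(CO)c1 | intermediate
5 | [2-(bromomethyl)-4-methoxy-6-methylphenoxy](tert-butyl)dimethylsilane | COc1cc(C)c(O[Si](C)(C)C(C)(C)C)c(CBr)c1 | intermediate
6 | prop-1-yn-1-ylmagnesium bromide (THF solution) | CC#C[Mg]Br | starting material
7 | [2-(but-2-yn-1-yl)-4-methoxy-6-methylphenoxy](tert-butyl)dimethylsilane | COc1cc(C)c(O[Si](C)(C)C(C)(C)C)c(CC#CC)c1 | intermediate
8 | (E)-alkenylzirconocene chloride, Cp2Zr(Cl) on C3' of the 1-arylbut-2-en-3-yl group (Cp drawn σ-bonded) | COc1cc(C)c(O[Si](C)(C)C(C)(C)C)c(C/C=C(\C)[Zr](Cl)(C2C=CC=C2)C2C=CC=C2)c1 | intermediate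
9 | {2-[(E)-3-bromobut-2-en-1-yl]-4-methoxy-6-methylphenoxy}(tert-butyl)dimethylsilane (west bromide) | COc1cc(C)c(O[Si](C)(C)C(C)(C)C)c(C/C=C(\C)Br)c1 | intermediate
10 | methyl (S)-3-hydroxy-2-methylpropanoate | COC(=O)[C@@H](C)CO | starting material
11 | methyl (2S)-2-methyl-3-[(triethylsilyl)oxy]propanoate | COC(=O)[C@@H](C)CO[Si](CC)(CC)CC | intermediate
12 | (2R)-2-methyl-3-[(triethylsilyl)oxy]propan-1-ol | OC[C@@H](C)CO[Si](CC)(CC)CC | intermediate
13 | (2S)-2-methyl-3-[(triethylsilyl)oxy]propyl 4-methylbenzenesulfonate | Cc1ccc(cc1)S(=O)(=O)OC[C@@H](C)CO[Si](CC)(CC)CC | intermediate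
14 | (4-bromobut-1-yn-1-yl)trimethylsilane | C[Si](C)(C)C#CCCBr | starting material
15 | [4-(trimethylsilyl)but-3-yn-1-yl]magnesium bromide | C[Si](C)(C)C#CCC[Mg]Br | intermediate
16 | triethyl{[(2R)-2-methyl-7-(trimethylsilyl)hept-6-yn-1-yl]oxy}silane | C[Si](C)(C)C#CCCC[C@@H](C)CO[Si](CC)(CC)CC | intermediate
17 | triethyl{[(2R)-2-methylhept-6-yn-1-yl]oxy}silane | C#CCCC[C@@H](C)CO[Si](CC)(CC)CC | intermediate
18 | 2-isopropoxy-4,4,5,5-tetramethyl-1,3,2-dioxaborolane | CC(C)OB1OC(C)(C)C(C)(C)O1 | starting material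
19 | dimethyl{(1E,6R)-2,6-dimethyl-7-[(triethylsilyl)oxy]hept-1-en-1-yl}alane | C[Al](C)/C=C(\C)CCC[C@@H](C)CO[Si](CC)(CC)CC | intermediate
20 | triethyl{[(2R,6E)-2,6-dimethyl-7-(4,4,5,5-tetramethyl-1,3,2-dioxaborolan-2-yl)hept-6-en-1-yl]oxy}silane (east boronate) | CC1(C)OB(/C=C(\C)CCC[C@@H](C)CO[Si](CC)(CC)CC)OC1(C)C | intermediate
21 | vinyllithium | [Li]C=C | starting material
22 | lithium vinyl{(1E,6R)-2,6-dimethyl-7-[(triethylsilyl)oxy]hept-1-en-1-yl}(pinacolato)borate | [Li+].C=C[B-]1(/C=C(\C)CCC[C@@H](C)CO[Si](CC)(CC)CC)OC(C)(C)C(C)(C)O1 | intermediate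
23 | tert-butyl{2-[(2E,5R,6E,11R)-3,7,11-trimethyl-5-(4,4,5,5-tetramethyl-1,3,2-dioxaborolan-2-yl)-12-[(triethylsilyl)oxy]dodeca-2,6-dien-1-yl]-4-methoxy-6-methylphenoxy}dimethylsilane | COc1cc(C)c(O[Si](C)(C)C(C)(C)C)c(C/C=C(\C)C[C@@H](B2OC(C)(C)C(C)(C)O2)/C=C(\C)CCC[C@@H](C)CO[Si](CC)(CC)CC)c1 | intermediate
24 | (2E,5R,6E,11R)-1-{2-[(tert-butyldimethylsilyl)oxy]-5-methoxy-3-methylphenyl}-3,7,11-trimethyl-12-[(triethylsilyl)oxy]dodeca-2,6-dien-5-ol | COc1cc(C)c(O[Si](C)(C)C(C)(C)C)c(C/C=C(\C)C[C@@H](O)/C=C(\C)CCC[C@@H](C)CO[Si](CC)(CC)CC)c1 | intermediate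
25 | tert-butyl{[(2E,5R,6E,11R)-1-{2-[(tert-butyldimethylsilyl)oxy]-5-methoxy-3-methylphenyl}-3,7,11-trimethyl-12-[(triethylsilyl)oxy]dodeca-2,6-dien-5-yl]oxy}dimethylsilane | COc1cc(C)c(O[Si](C)(C)C(C)(C)C)c(C/C=C(\C)C[C@@H](O[Si](C)(C)C(C)(C)C)/C=C(\C)CCC[C@@H](C)CO[Si](CC)(CC)CC)c1 | intermediate
26 | (2R,6E,8R,10E)-8-[(tert-butyldimethylsilyl)oxy]-12-{2-[(tert-butyldimethylsilyl)oxy]-5-methoxy-3-methylphenyl}-2,6,10-trimethyldodeca-6,10-dien-1-ol | COc1cc(C)c(O[Si](C)(C)C(C)(C)C)c(C/C=C(\C)C[C@@H](O[Si](C)(C)C(C)(C)C)/C=C(\C)CCC[C@@H](C)CO)c1 | intermediate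
27 | (2R,6E,8R,10E)-8-[(tert-butyldimethylsilyl)oxy]-12-{2-[(tert-butyldimethylsilyl)oxy]-5-methoxy-3-methylphenyl}-2,6,10-trimethyldodeca-6,10-dienal | COc1cc(C)c(O[Si](C)(C)C(C)(C)C)c(C/C=C(\C)C[C@@H](O[Si](C)(C)C(C)(C)C)/C=C(\C)CCC[C@@H](C)C=O)c1 | intermediate
28 | 1-chloro-3-methylbut-2-ene (prenyl chloride) | CC(C)=CCCl | starting material
29 | (3-methylbut-2-en-1-yl)barium chloride | CC(C)=CC[Ba]Cl | intermediate
30 | (6R,10E,12R,14E)-12-[(tert-butyldimethylsilyl)oxy]-16-{2-[(tert-butyldimethylsilyl)oxy]-5-methoxy-3-methylphenyl}-2,6,10,14-tetramethylhexadeca-2,10,14-trien-5-ol, both C5 (C12') epimers | COc1cc(C)c(O[Si](C)(C)C(C)(C)C)c(C/C=C(\C)C[C@@H](O[Si](C)(C)C(C)(C)C)/C=C(\C)CCC[C@@H](C)C(O)CC=C(C)C)c1 | intermediate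
31 | (6R,10E,12R,14E)-12-[(tert-butyldimethylsilyl)oxy]-16-{2-[(tert-butyldimethylsilyl)oxy]-5-methoxy-3-methylphenyl}-2,6,10,14-tetramethylhexadeca-2,10,14-trien-5-one | COc1cc(C)c(O[Si](C)(C)C(C)(C)C)c(C/C=C(\C)C[C@@H](O[Si](C)(C)C(C)(C)C)/C=C(\C)CCC[C@@H](C)C(=O)CC=C(C)C)c1 | intermediate
32 | (6R,10E,12R,14E)-12-hydroxy-16-(2-hydroxy-5-methoxy-3-methylphenyl)-2,6,10,14-tetramethylhexadeca-2,10,14-trien-5-one (2'E,5'R,6'E,11'R in chain locants) | COc1cc(C)c(O)c(C/C=C(\C)C[C@@H](O)/C=C(\C)CCC[C@@H](C)C(=O)CC=C(C)C)c1 | target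

**Count and risks**

Total: 20 steps. Longest linear sequence: 14 steps (steps 1–6 or 7–12, then 13–20).

Steps most likely to fail:

1. Step 13. The hindered partners may slow oxidative addition and the palladium-induced 1,2-shift, so that direct alkenyl transfer from boron to palladium (Suzuki–Miyaura coupling) takes over, or the enantioface selection at the vinyl group may be weak. The fallback sets out from 9 and 17 and comes back at 24. Bromide 9 is converted by bromine–lithium exchange (t-BuLi, Et2O, −78 °C) and opening of ethylene oxide (BF3·OEt2) into the homoallylic alcohol (E)-5-aryl-3-methylpent-3-en-1-ol F1, which is oxidised with buffered Dess–Martin periodinane to the β,γ-unsaturated aldehyde F2. Alkyne 17 is carried through Negishi carboalumination and iodine quench to the (E)-alkenyl iodide F3. A Nozaki–Hiyama–Kishi coupling (CrCl2, NiCl2 cat., DMSO/THF) of F3 with F2 gives the allylic alcohol as a C5' epimer mixture F4. Dess–Martin oxidation leads to the enone F5, and Corey–Bakshi–Shibata reduction with the (S)-oxazaborolidine and BH3·SMe2 should deliver 24. On the usual large/small model the alkenyl group acts as the large substituent, which points to 5'R.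

2. Step 18. Formation of active barium may be incomplete, the prenyl metal may attack through its γ-terminus to give the reverse-prenyl adduct, or the α-branched aldehyde may enolise. The fallback sets out from 27 and comes back at 31. Lithiated 3-methylbut-2-enyl phenyl sulfone (commercial sulfone, n-BuLi, THF, −78 °C) adds to 27 through its sulfonyl-bearing carbon to give the β-hydroxy sulfone F6. Dess–Martin oxidation gives the β-keto sulfone F7. Reductive desulfonylation with SmI2 in THF/MeOH at −78 °C, with kinetic α-protonation of the resulting dienolate, should give the β,γ-unsaturated ketone 31.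

3. Step 6. Zirconium may not settle fully on the methyl-bearing carbon, giving an inseparable regioisomeric bromide, and NBS may brominate the electron-rich ring. The fallback sets out from 5 and comes back at 9. Zinc insertion (Zn dust, LiCl, THF) converts 5 into the benzylic zinc bromide F8. Anti addition of iodine monobromide (IBr) to propyne gives (E)-2-bromo-1-iodoprop-1-ene F9. A Negishi coupling with Pd(PPh3)4 (zerovalent palladium) at room temperature, selective for the carbon–iodine bond, should join F8 and F9 to give 9 with the E geometry fixed by the dihalide.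

**Further compounds**

F1 | step 13 | (E)-5-{2-[(tert-butyldimethylsilyl)oxy]-5-methoxy-3-methylphenyl}-3-methylpent-3-en-1-ol | COc1cc(C)c(O[Si](C)(C)C(C)(C)C)c(C/C=C(\C)CCO)c1
F2 | step 13 | (E)-5-{2-[(tert-butyldimethylsilyl)oxy]-5-methoxy-3-methylphenyl}-3-methylpent-3-enal | COc1cc(C)c(O[Si](C)(C)C(C)(C)C)c(C/C=C(\C)CC=O)c1
F3 | step 13 | triethyl{[(2R,6E)-7-iodo-2,6-dimethylhept-6-en-1-yl]oxy}silane | I/C=C(\C)CCC[C@@H](C)CO[Si](CC)(CC)CC
F4 | step 13 | (2E,6E,11R)-1-{2-[(tert-butyldimethylsilyl)oxy]-5-methoxy-3-methylphenyl}-3,7,11-trimethyl-12-[(triethylsilyl)oxy]dodeca-2,6-dien-5-ol, both C5' epimers | COc1cc(C)c(O[Si](C)(C)C(C)(C)C)c(C/C=C(\C)CC(O)/C=C(\C)CCC[C@@H](C)CO[Si](CC)(CC)CC)c1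
F5 | step 13 | (2E,6E,11R)-1-{2-[(tert-butyldimethylsilyl)oxy]-5-methoxy-3-methylphenyl}-3,7,11-trimethyl-12-[(triethylsilyl)oxy]dodeca-2,6-dien-5-one | COc1cc(C)c(O[Si](C)(C)C(C)(C)C)c(C/C=C(\C)CC(=O)/C=C(\C)CCC[C@@H](C)CO[Si](CC)(CC)CC)c1
F6 | step 18 | β-hydroxy sulfone: 30 bearing a phenylsulfonyl group on C13', mixture of C12' and C13' epimers | COc1cc(C)c(O[Si](C)(C)C(C)(C)C)c(C/C=C(\C)C[C@@H](O[Si](C)(C)C(C)(C)C)/C=C(\C)CCC[C@@H](C)C(O)C(C=C(C)C)S(=O)(=O)c2ccccc2)c1
F7 | step 18 | β-keto sulfone: 31 bearing a phenylsulfonyl group on C13', mixture of C13' epimers | COc1cc(C)c(O[Si](C)(C)C(C)(C)C)c(C/C=C(\C)C[C@@H](O[Si](C)(C)C(C)(C)C)/C=C(\C)CCC[C@@H](C)C(=O)C(C=C(C)C)S(=O)(=O)c2ccccc2)c1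
F8 | step 6 | {2-[(tert-butyldimethylsilyl)oxy]-5-methoxy-3-methylbenzyl}zinc bromide | COc1cc(C)c(O[Si](C)(C)C(C)(C)C)c(C[Zn]Br)c1
F9 | step 6 | (E)-2-bromo-1-iodoprop-1-ene | I/C=C(\C)Br
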